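**Plan**

- Retrosynthesis (drimane numbering: C1–C10 for the decalin, C11 for the CH2 on C9): cut C11–C12 (bicycle CH2 to C1 of a farnesyl unit), then C9=C11 of a methylidene precursor back to a C9 ketone, then C5–C10 and C7=C8 together, then C5=C6 and C1–C2 of the open chain.
- Enabling feature: ring B holds its only double bond, C7=C8, next to C9, so it is a masked 2-methylcyclohex-2-enone (C9=O). In that enone C10–C9–C8 is the twofold nucleophile of one ketone and C5–C6–C7 an enal twofold electrophile. C5–C10 is also the last bond of ring A, so an open C14 chain can close both rings in one event.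
- Forward order: open chain by conjugate addition (regiodefined silyl enol ether) and cross-metathesis; rings A and B together in step 5; C11 by methylenation and hydroboration; the C15 chain by copper-catalysed Grignard coupling.
- Stereochemistry: C5 from the chiral amine (face of the iminium ion), C10 from the chair of the ring A closure (trans fusion), C9 from hydroboration anti to the axial C10 methyl. The E alkenes of the chain come unchanged from (2E,6E)-farnesyl bromide.

Key step: step 5

Remark: silyl enol ethers 6 and 8 are carried as E/Z mixtures, because both geometries place the same carbon (C10) at the reacting terminus and converge on one configuration there.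

**Route**

Step 1
Reactants: 1 methyl 3,3-dimethylpent-4-enoate
Product: 2 3,3-dimethylpent-4-en-1-ol
Conditions: LiAlH4, Et2O, 0 → 23 °C; aqueous NaOH work-up
Reagents that add atoms: none
Why: Hydride reduction of an unhindered methyl ester to the primary alcohol, which leaves the isolated vinyl group untouched.

Step 2
Reactants: 2 3,3-dimethylpent-4-en-1-ol
Product: 3 5-iodo-3,3-dimethylpent-1-ene
Conditions: PPh3, I2, imidazole, CH2Cl2, 0 → 23 °C
Reagents that add atoms: iodine, II
Why: Appel-type iodination, in which iodide displaces the oxyphosphonium group of a primary alcohol by SN2.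

Step 3
Reactants: 3 5-iodo-3,3-dimethylpent-1-ene; 4 2-methylpent-1-en-3-one
Product: 6 triethyl[(4,8,8-trimethyldeca-3,9-dien-3-yl)oxy]silane (E/Z mixture), via Grignard reagent 5 (not isolated)
Conditions: Mg, THF, 40 °C; then CuBr·SMe2 (10 mol %), HMPA, Et3SiCl, 4, THF, −78 °C; Et3N, then pentane/aqueous NaHCO3 work-up
Reagents that add atoms: chlorotriethylsilane, CC[Si](Cl)(CC)CC
Why: Copper-catalysed, silyl chloride-accelerated conjugate addition of the Grignard reagent to the unsubstituted β-carbon of the vinyl ketone, with O-silylation of the enolate, should give the tetrasubstituted enol ether with its double bond fixed at C10=C9, which enolisation of the free ketone would not deliver selectively.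

Step 4
Reactants: 6 triethyl[(4,8,8-trimethyldeca-3,9-dien-3-yl)oxy]silane; 7 (E)-but-2-enal
Product: 8 (2E)-4,4,8-trimethyl-9-[(triethylsilyl)oxy]undeca-2,8-dienal (8E/8Z mixture)
Conditions: 7 (5 equiv), second-generation Hoveyda–Grubbs catalyst RuCl2(H2IMes)(=CH-C6H4-2-OiPr) (5 mol %), base-washed CH2Cl2, 40 °C
Reagents that add atoms: none
Why: Olefin cross-metathesis, in which the vinyl group on the quaternary carbon does not homodimerise and should couple with the electron-poor partner used in excess to give the (E)-enal, while the tetrasubstituted enol ether is too hindered to engage the ruthenium carbene.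

Step 5
Reactants: 8 (2E)-4,4,8-trimethyl-9-[(triethylsilyl)oxy]undeca-2,8-dienal
Product: 10 (4aS,8aS)-2,5,5,8a-tetramethyl-4a,5,6,7,8,8a-hexahydronaphthalen-1(4H)-one, via keto aldehyde 9 (not isolated)
Conditions: (S)-2-[diphenyl(trimethylsilyloxy)methyl]pyrrolidine (20 mol %), 4-O2NC6H4CO2H (20 mol %), H2O (2 equiv), CH2Cl2, −20 → 23 °C; then PhMe, TsOH·H2O (30 mol %), 70 °C, same flask
Reagents that add atoms: none
Why: Proposed new method: the amine condenses with the aldehyde of 8 to an (E)-iminium ion whose β-carbon C5 is attacked by C10 of the tethered silyl enol ether, water takes the silyl group to leave keto aldehyde 9, and under TsOH the ethyl ketone of 9 enolises toward C8 and condenses with the C7 aldehyde to the C7=C8 enone. The closest known reaction types are the amine-catalysed Mukaiyama–Michael addition of silyl enol ethers to enal-derived iminium ions and the acid-mediated aldol condensation that ends a Robinson-type annulation; new is their intramolecular union on an acyclic tetrasubstituted enol ether that builds a quaternary carbon next to a neopentyl carbon. Ring A closes in the 6-(enolexo)-exo-trig mode and ring B in the 6-(enolendo)-exo-trig mode. C5 is set by the catalyst, whose CPh2OSiMe3 group screens one face of the s-trans iminium ion so that, by the sense known for carbon nucleophiles adding to β-substituted enals, the (S)-amine should give 5S; C10 is set by the chair of the ring A closure, in which the iminium chain on C5 and the bulky enol ether carbon C9 lie equatorial and the small methyl axial, placing the C10 methyl anti to H-5 (10S, trans fusion). The step needs conjugate instead of carbonyl attack and attack through C10 instead of C8: the tether allows a six-membered ring only for C10 on C5 (the alternatives are eight-membered), the enol ether double bond fixed in step 3 puts the nucleophile at C10, C8 can enolise only after C10 is quaternary, and the enal cannot enolise because C4 is quaternary.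

Step 6
Reactants: 10 (4aS,8aS)-2,5,5,8a-tetramethyl-4a,5,6,7,8,8a-hexahydronaphthalen-1(4H)-one
Product: 11 (4aS,8aS)-2,5,5,8a-tetramethyl-1-methylidene-1,4,4a,5,6,7,8,8a-octahydronaphthalene
Conditions: Ph3PCH3Br (3 equiv), KOtBu (3 equiv), PhMe, 90 °C
Reagents that add atoms: methyltriphenylphosphonium bromide, C[P+](c1ccccc1)(c1ccccc1)c1ccccc1.[Br-]
Why: Wittig methylenation with the smallest ylide under forcing conditions should convert the hindered C9 carbonyl into the exocyclic alkene; C5 and C10 cannot epimerise.

Step 7
Reactants: 11 (4aS,8aS)-2,5,5,8a-tetramethyl-1-methylidene-1,4,4a,5,6,7,8,8a-octahydronaphthalene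
Product: 13 [(1S,4aS,8aS)-2,5,5,8a-tetramethyl-1,4,4a,5,6,7,8,8a-octahydronaphthalen-1-yl]methanol (drimenol), via alkylborane 12 (not isolated)
Conditions: 9-BBN (1.5 equiv), THF, 0 → 50 °C; then NaOH, H2O2, H2O/THF, 0 → 23 °C
Reagents that add atoms: hydrogen peroxide, OO
Why: Hydroboration–oxidation, in which 9-BBN should add only to the 1,1-disubstituted exocyclic alkene with boron at terminal C11 and deliver hydrogen to C9 from the face anti to the axial C10 methyl, giving α-H and a β-CH2OH arm at C9 (9S), with retention on oxidation.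

Step 8
Reactants: 13 [(1S,4aS,8aS)-2,5,5,8a-tetramethyl-1,4,4a,5,6,7,8,8a-octahydronaphthalen-1-yl]methanol
Product: 14 (1S,4aS,8aS)-1-(iodomethyl)-2,5,5,8a-tetramethyl-1,4,4a,5,6,7,8,8a-octahydronaphthalene
Conditions: PPh3, I2, imidazole, CH2Cl2, 0 → 23 °C
Reagents that add atoms: iodine, II
Why: Appel-type iodination of a primary alcohol, which changes only C11 and leaves the adjacent C9 centre and the homoallylic alkene untouched.

Step 9
Reactants: 14 (1S,4aS,8aS)-1-(iodomethyl)-2,5,5,8a-tetramethyl-1,4,4a,5,6,7,8,8a-octahydronaphthalene; 15 (2E,6E)-1-bromo-3,7,11-trimethyldodeca-2,6,10-triene (farnesyl bromide)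
Product: 17 (1S,4aS,8aS)-2,5,5,8a-tetramethyl-1-[(3E,7E)-4,8,12-trimethyltrideca-3,7,11-trien-1-yl]-1,4,4a,5,6,7,8,8a-octahydronaphthalene (target), via Grignard reagent 16 (not isolated)
Conditions: Mg (activated), THF, 45 °C; then 15 (1.5 equiv), Li2CuCl4 (5 mol %), THF, −78 → 0 °C
Reagents that add atoms: none
Why: Copper-catalysed coupling of a primary alkyl Grignard reagent with a primary allylic bromide should occur at the unhindered CH2 terminus (the other allylic terminus is fully substituted), so the chain is joined with its E alkenes intact and C9, one carbon from the reacting site, is not affected.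

**Compound list**

1 | methyl 3,3-dimethylpent-4-enoate | COC(=O)CC(C)(C)C=C | starting material
2 | 3,3-dimethylpent-4-en-1-ol | OCCC(C)(C)C=C | intermediate
3 | 5-iodo-3,3-dimethylpent-1-ene | ICCC(C)(C)C=C | intermediate
4 | 2-methylpent-1-en-3-one | CCC(=O)C(C)=C | starting material
5 | (3,3-dimethylpent-4-en-1-yl)magnesium iodide | C=CC(C)(C)CC[Mg]I | intermediate
6 | triethyl[(4,8,8-trimethyldeca-3,9-dien-3-yl)oxy]silane (E/Z mixture) | CCC(O[Si](CC)(CC)CC)=C(C)CCCC(C)(C)C=C | intermediate
7 | (E)-but-2-enal | C/C=C/C=O | starting material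
8 | (2E)-4,4,8-trimethyl-9-[(triethylsilyl)oxy]undeca-2,8-dienal (8E/8Z mixture) | CCC(O[Si](CC)(CC)CC)=C(C)CCCC(C)(C)/C=C/C=O | intermediate
9 | 2-[(1S,6S)-2,2,6-trimethyl-6-propanoylcyclohexyl]acetaldehyde | O=CC[C@H]1C(C)(C)CCC[C@]1(C)C(=O)CC | intermediate
10 | (4aS,8aS)-2,5,5,8a-tetramethyl-4a,5,6,7,8,8a-hexahydronaphthalen-1(4H)-one | O=C1C(C)=CC[C@H]2C(C)(C)CCC[C@]12C | intermediate
11 | (4aS,8aS)-2,5,5,8a-tetramethyl-1-methylidene-1,4,4a,5,6,7,8,8a-octahydronaphthalene | C=C1C(C)=CC[C@H]2C(C)(C)CCC[C@]12C | intermediate
12 | 9-{[(1S,4aS,8aR)-2,5,5,8a-tetramethyl-1,4,4a,5,6,7,8,8a-octahydronaphthalen-1-yl]methyl}-9-borabicyclo[3.3.1]nonane | B3(C4CCCC3CCC4)C[C@H]1C(C)=CC[C@H]2C(C)(C)CCC[C@]12C | intermediate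
13 | [(1S,4aS,8aS)-2,5,5,8a-tetramethyl-1,4,4a,5,6,7,8,8a-octahydronaphthalen-1-yl]methanol (drimenol) | OC[C@H]1C(C)=CC[C@H]2C(C)(C)CCC[C@]12C | intermediate
14 | (1S,4aS,8aS)-1-(iodomethyl)-2,5,5,8a-tetramethyl-1,4,4a,5,6,7,8,8a-octahydronaphthalene | IC[C@H]1C(C)=CC[C@H]2C(C)(C)CCC[C@]12C | intermediate
15 | (2E,6E)-1-bromo-3,7,11-trimethyldodeca-2,6,10-triene (farnesyl bromide) | CC(C)=CCC/C(C)=C/CC/C(C)=C/CBr | starting material
16 | {[(1S,4aS,8aS)-2,5,5,8a-tetramethyl-1,4,4a,5,6,7,8,8a-octahydronaphthalen-1-yl]methyl}magnesium iodide | I[Mg]C[C@H]1C(C)=CC[C@H]2C(C)(C)CCC[C@]12C | intermediate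
17 | (1S,4aS,8aS)-2,5,5,8a-tetramethyl-1-[(3E,7E)-4,8,12-trimethyltrideca-3,7,11-trien-1-yl]-1,4,4a,5,6,7,8,8a-octahydronaphthalene | CC(C)=CCC/C(C)=C/CC/C(C)=C/CC[C@H]1C(C)=CC[C@H]2C(C)(C)CCC[C@]12C | target

**Step count**

Total steps: 9. Longest linear sequence: 9 steps (1 → 17); 4, 7 and 15 are bought and enter at steps 3, 4 and 9.

**Steps most likely to fail**

Step 5 (the new step). The silyl group may be lost by protonation before C10 reaches the hindered C5, leaving a ketone that does not cyclise. The closure may also proceed with poor facial or chair control, eroding enantiomeric or trans/cis purity. The fallback uses known chemistry, sets out from 8 and returns at 10. The ring A closure is run as a Lewis acid intramolecular Mukaiyama–Michael addition (TiCl4, CH2Cl2, −78 °C), which after aqueous work-up should give racemic 2-[(1S*,6S*)-2,2,6-trimethyl-6-propanoylcyclohexyl]acetaldehyde F1. Acid-mediated aldol condensation (TsOH·H2O, PhMe, 80 °C) then closes ring B to racemic (4aS*,8aS*)-2,5,5,8a-tetramethyl-4a,5,6,7,8,8a-hexahydronaphthalen-1(4H)-one F2. The enantiomers of F2 are separated by preparative chromatography on a chiral stationary phase (cellulose tris(3,5-dimethylphenylcarbamate)), and the (4aS,8aS) enantiomer is 10. Catalyst control is thus replaced by resolution.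

Step 9. Magnesium insertion into the β-branched iodide may be sluggish, Wurtz-type homocoupling may compete, or attack at the substituted allylic terminus may transpose the first chain alkene. The fallback sets out from 14 and returns at 17, carrying the C11 carbanion as a sulfone. TolSO2Na (DMF, 80 °C) displaces iodide to give (1S,4aS,8aS)-2,5,5,8a-tetramethyl-1-[(4-methylbenzenesulfonyl)methyl]-1,4,4a,5,6,7,8,8a-octahydronaphthalene F3. Deprotonation with n-BuLi (THF, −78 °C) and alkylation with 15 should give the chain-extended sulfone F4 as a mixture of epimers at the sulfonyl-bearing carbon, the soft carbanion attacking the CH2Br terminus. Reductive desulfonylation with Na(Hg), Na2HPO4, MeOH/THF, −20 °C then gives 17.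

Step 6. The ylide may deprotonate C6 (dienolate formation) instead of adding to the carbonyl flanked by quaternary C10, returning starting or deconjugated ketone. The fallback sets out from 10 and returns at 11 by a Peterson olefination. Me3SiCH2Li with anhydrous CeCl3 (THF, −78 °C) adds to the C9 carbonyl anti to the angular methyl to give (1S,4aS,8aS)-2,5,5,8a-tetramethyl-1-[(trimethylsilyl)methyl]-1,4,4a,5,6,7,8,8a-octahydronaphthalen-1-ol F5. Syn-elimination with KH (THF, 0 → 23 °C) then gives 11.

**Further compounds**

F1 | step 5 | racemic 2-[(1S*,6S*)-2,2,6-trimethyl-6-propanoylcyclohexyl]acetaldehyde | O=CC[C@H]1C(C)(C)CCC[C@]1(C)C(=O)CC.O=CC[C@@H]1C(C)(C)CCC[C@@]1(C)C(=O)CC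
F2 | step 5 | racemic (4aS*,8aS*)-2,5,5,8a-tetramethyl-4a,5,6,7,8,8a-hexahydronaphthalen-1(4H)-one | O=C1C(C)=CC[C@H]2C(C)(C)CCC[C@]12C.O=C1C(C)=CC[C@@H]2C(C)(C)CCC[C@@]12C
F3 | step 9 | (1S,4aS,8aS)-2,5,5,8a-tetramethyl-1-[(4-methylbenzenesulfonyl)methyl]-1,4,4a,5,6,7,8,8a-octahydronaphthalene | Cc1ccc(cc1)S(=O)(=O)C[C@H]1C(C)=CC[C@H]2C(C)(C)CCC[C@]12C
F4 | step 9 | (1S,4aS,8aS)-2,5,5,8a-tetramethyl-1-[(3E,7E)-4,8,12-trimethyl-1-(4-methylbenzenesulfonyl)trideca-3,7,11-trien-1-yl]-1,4,4a,5,6,7,8,8a-octahydronaphthalene (mixture of epimers at the sulfonyl-bearing carbon) | CC(C)=CCC/C(C)=C/CC/C(C)=C/CC([C@H]1C(C)=CC[C@H]2C(C)(C)CCC[C@]12C)S(=O)(=O)c1ccc(C)cc1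
F5 | step 6 | (1S,4aS,8aS)-2,5,5,8a-tetramethyl-1-[(trimethylsilyl)methyl]-1,4,4a,5,6,7,8,8a-octahydronaphthalen-1-ol | C[Si](C)(C)C[C@]1(O)C(C)=CC[C@H]2C(C)(C)CCC[C@]12C
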